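**Retrosynthetic overview**
- The target, 4,6-bis(4-hydroxybenzyl)-5-(2-phenylethyl)resorcinol, is cut at both ArCH2–C(aryl) bonds at once. This gives dihydropinosylvin plus two molecules of 4-hydroxybenzyl alcohol, joined in a three-component double Friedel–Crafts alkylation via p-quinone methide.
- Enabling feature: the central ring is a resorcinol whose C4 and C6 (the carbons carrying the two ArCH2 groups) are each ortho to one OH and para to the other. They are exchanged by the mirror plane through C2, C5 and the phenethyl chain. Each benzyl arm carries a para-OH, so its CH2 is a latent p-quinone methide terminus.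
- Dihydropinosylvin comes from (E)-3,5-bis(benzyloxy)stilbene by C=C hydrogenation and double O-debenzylation in one pot. The stilbene comes from 3,5-bis(benzyloxy)benzaldehyde and diethyl benzylphosphonate (Horner–Wadsworth–Emmons).
- No ring is formed in the route: all four benzene rings are bought intact.

Key step: step 3

Remark: the target has no stereocentre and is achiral (mirror-symmetric), so no absolute configuration has to be set.

**Step 1**
Reactants: 1 3,5-bis(benzyloxy)benzaldehyde; 2 diethyl benzylphosphonate
Product: 4 1,3-bis(benzyloxy)-5-[(E)-2-phenylethenyl]benzene, via potassium phosphonate carbanion 3 (not isolated)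
Conditions: KOtBu, DMF, 0 °C → rt
Reagents that add atoms: none
Why: Horner–Wadsworth–Emmons olefination, in which carbanion 3 adds to the non-enolisable aryl aldehyde and the oxaphosphetane collapses to the conjugated E-stilbene (the geometry is erased in step 2 in any case), the benzyl ethers being inert to base.

**Step 2**
Reactants: 4 1,3-bis(benzyloxy)-5-[(E)-2-phenylethenyl]benzene
Product: 7 5-(2-phenylethyl)benzene-1,3-diol (dihydropinosylvin), via saturated dibenzyl ether 5 (not isolated), via mono-benzyl ether 6 (not isolated)
Conditions: H2 (1–3 atm), 10% Pd/C, EtOAc/MeOH, rt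
Reagents that add atoms: none
Why: Catalytic hydrogenation over Pd/C should saturate the stilbene C=C first and then cleave both aryl benzyl ethers by hydrogenolysis, leaving the arene rings and the CH2–CH2 bridge untouched and creating no stereocentre.

**Step 3**
Reactants: 7 5-(2-phenylethyl)benzene-1,3-diol; 8 4-hydroxybenzyl alcohol (2.1 equiv)
Product: 11 4,6-bis[(4-hydroxyphenyl)methyl]-5-(2-phenylethyl)benzene-1,3-diol (target), via p-quinone methide 9 (not isolated), via mono-benzylated resorcinol 10 (not isolated)
Conditions: 8 added slowly, TsOH·H2O (5 mol %), HFIP, 0 °C → rt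
Reagents that add atoms: none
Why: Acid in the ionising solvent HFIP converts 8 reversibly into p-quinone methide 9 (as its O-protonated form, the 4-hydroxybenzyl cation), which is attacked by C4 of the resorcinol ring of 7 and, after re-aromatisation to 10, a second equivalent of 9 is attacked by the mirror-related C6, so that both ArCH2–C(aryl) bonds of the target arise in one three-component operation. The closest known reaction type is the Friedel–Crafts hydroxybenzylation of resorcinols and other polyphenols with 4-hydroxybenzyl alcohols via p-quinone methides, as in resorcinol–phenolic resin chemistry and in HFIP-promoted benzylations with electron-rich benzylic alcohols. No ring is closed and no stereocentre is formed, so only site selectivity and chemoselectivity are required. Site selectivity for C4/C6 over C2 should follow from the innate preference of resorcinols to react para to one hydroxyl and ortho to the other (the positions also taken in the 4,6-dihalogenation and the formylation of 5-alkylresorcinols), C2 being buried between two solvated hydroxyls. Chemoselectivity for the resorcinol nucleus over the mono-phenolic rings of 8, 10 and 11 rests on its much higher nucleophilicity and is reinforced by the slow addition of 8, which keeps the concentration of 9 low and disfavours self-condensation, while any benzyl aryl ether or bis(4-hydroxybenzyl) ether formed by O-attack re-ionises under the acid and is funnelled to C-alkylation. The limited charge of 8 and the low temperature are meant to hold back a third alkylation at C2.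

**Compound list**
1 | 3,5-bis(benzyloxy)benzaldehyde | O=Cc1cc(OCc2ccccc2)cc(OCc2ccccc2)c1 | starting material
2 | diethyl benzylphosphonate | CCOP(=O)(Cc1ccccc1)OCC | starting material
3 | potassium salt of the carbanion of diethyl benzylphosphonate (formed in situ) | CCOP(=O)([CH-]c1ccccc1)OCC.[K+] | intermediate
4 | 1,3-bis(benzyloxy)-5-[(E)-2-phenylethenyl]benzene | c1ccccc1/C=C/c1cc(OCc2ccccc2)cc(OCc2ccccc2)c1 | intermediate
5 | 1,3-bis(benzyloxy)-5-(2-phenylethyl)benzene (formed in situ) | c1ccccc1CCc1cc(OCc2ccccc2)cc(OCc2ccccc2)c1 | intermediate
6 | 3-(benzyloxy)-5-(2-phenylethyl)phenol (formed in situ) | Oc1cc(OCc2ccccc2)cc(CCc2ccccc2)c1 | intermediate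
7 | 5-(2-phenylethyl)benzene-1,3-diol (dihydropinosylvin) | Oc1cc(O)cc(CCc2ccccc2)c1 | intermediate
8 | 4-hydroxybenzyl alcohol | OCc1ccc(O)cc1 | starting material
9 | 4-methylidenecyclohexa-2,5-dien-1-one (p-quinone methide, formed in situ) | C=C1C=CC(=O)C=C1 | intermediate
10 | 4-[(4-hydroxyphenyl)methyl]-5-(2-phenylethyl)benzene-1,3-diol (formed in situ) | Oc1ccc(Cc2c(O)cc(O)cc2CCc2ccccc2)cc1 | intermediate
11 | 4,6-bis[(4-hydroxyphenyl)methyl]-5-(2-phenylethyl)benzene-1,3-diol | Oc1ccc(Cc2c(O)cc(O)c(Cc3ccc(O)cc3)c2CCc2ccccc2)cc1 | target

**Total step count:** 3
**Longest linear sequence:** 3 steps (1 → 4 → 7 → 11)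

**Steps most likely to fail**

1. Step 3. The risks are alkylation at C2 between the two hydroxyls competing with attack at C4/C6, a third alkylation of the product, and self-condensation of the hydroxybenzyl electrophile into oligomers. The fallback fixes the sites by halogenation and makes the two bonds by cross-coupling. It sets out from 7 and comes back at 11. Dibromination of 7 with NBS (2 equiv, CH2Cl2/MeCN, −78 → 0 °C) should give 4,6-dibromo-5-(2-phenylethyl)benzene-1,3-diol F1, with C2–H left in place. O-Methylation (MeI, K2CO3, acetone) would give 2,4-dibromo-1,5-dimethoxy-3-(2-phenylethyl)benzene F2. A double Negishi coupling with commercial 4-methoxybenzylzinc chloride (Pd(OAc)2/SPhos, THF, 60 °C) should give 1,5-dimethoxy-2,4-bis[(4-methoxyphenyl)methyl]-3-(2-phenylethyl)benzene F3. Global demethylation (BBr3, CH2Cl2, −78 °C → rt) would then deliver 11.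

2. Step 2. The risk is stalling of the ether hydrogenolysis after the alkene is saturated (for example by catalyst poisoning from phosphorus-containing residues), which would leave partly benzylated material. The fallback separates the two events and removes the benzyl groups without a metal catalyst. It sets out from 4 and comes back at 7. Lewis-acid debenzylation with a cation scavenger (BCl3, pentamethylbenzene, CH2Cl2, −78 °C) should give 5-[(E)-2-phenylethenyl]benzene-1,3-diol (pinosylvin) F4. Diimide reduction of the C=C bond (TsNHNH2, NaOAc, THF/H2O, reflux) would then give 7.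

3. Step 1. The risk is incomplete olefination through slow or reversible deprotonation of the weakly acidic benzylphosphonate, together with base-induced degradation of the aldehyde. The fallback replaces olefination by addition and elimination. It sets out from 1 and comes back at 4. Addition of benzylmagnesium chloride (THF, 0 °C) should give racemic 1-[3,5-bis(benzyloxy)phenyl]-2-phenylethan-1-ol F5. Acid-catalysed dehydration (TsOH cat., toluene, reflux, Dean–Stark) should lead to the conjugated E-stilbene 4.

**Further compounds**
F1 | step 3 | 4,6-dibromo-5-(2-phenylethyl)benzene-1,3-diol | Oc1cc(O)c(Br)c(CCc2ccccc2)c1Br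
F2 | step 3 | 2,4-dibromo-1,5-dimethoxy-3-(2-phenylethyl)benzene | COc1cc(OC)c(Br)c(CCc2ccccc2)c1Br
F3 | step 3 | 1,5-dimethoxy-2,4-bis[(4-methoxyphenyl)methyl]-3-(2-phenylethyl)benzene | COc1ccc(Cc2c(OC)cc(OC)c(Cc3ccc(OC)cc3)c2CCc2ccccc2)cc1
F4 | step 2 | 5-[(E)-2-phenylethenyl]benzene-1,3-diol (pinosylvin) | Oc1cc(O)cc(/C=C/c2ccccc2)c1
F5 | step 1 | 1-[3,5-bis(benzyloxy)phenyl]-2-phenylethan-1-ol (racemic) | OC(Cc1ccccc1)c1cc(OCc2ccccc2)cc(OCc2ccccc2)c1
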